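**Retrosynthetic overview**

1. The strategy rests on two features of the quinone C3 side chain. Chain carbons C1'–C14' carry methyl-bearing CH centres at C3', C7' and C11' (1,5-spaced, one spatial sense), which is the reduced form of a single all-E farnesyl unit. The chain ends in a cis-1,3-disubstituted cyclopentane (C15'–C18' plus one ring CH2) carrying the exocyclic methine C19', which maps onto a cis-fused cyclopentene butyrolactone.
2. The quinone is unmasked last from its dimethyl ether. Before that, all three chain stereocentres are set at once by iridium-catalysed asymmetric hydrogenation of the assembled all-E triene.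
3. The triene comes from a 12-oxygenated farnesyl bromide used as a two-ended linchpin: sulfone alkylation at C13'–C14' (ring sulfone), then at C1'–C2' (naphthylmethyl sulfone), then removal of both sulfonyl groups.
4. Ring piece: two palladium allylic alkylations with net retention (C18', then C15') bracket a convex-face lactone methylation (C19'); the tail is joined at C20'–C21' by copper-catalysed coupling.
5. Ring order: the cyclopentane is bought and never built; a temporary γ-lactone is closed (step 4) and opened (step 6); the naphthalene is bought.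

Key step: step 25

**Remarks on the chemistry**

- Locants: C1' (on quinone C3) to C14' for the chain, C15'–C18' for the substituted ring carbons and their two CH2 neighbours C16'/C17', C19'–C23' for the tail.
- Sodium, lithium and magnesium salts formed by simple deprotonation of a numbered compound are treated as that compound in its reactive form.
- Sulfonyl-bearing carbons in 3, 9, 10, 24–26 and 32 form as epimer mixtures; this is harmless because each later becomes CH2.
- In step 25, cod is 1,5-cyclooctadiene and L* is the pyridine–phosphinite (S)-2-phenyl-7-[(di-o-tolylphosphanyl)oxy]-6,7-dihydro-5H-cyclopenta[b]pyridine. The sense of induction was assigned on paper, so the antipode to use is the one that converts 18 into (3R,7R)-3,7,11-trimethyldodecan-1-ol in a control hydrogenation.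

**Route**

Step 1
Reactants: 1 (1S,4R)-cis-4-acetoxycyclopent-2-en-1-ol; 2 methyl (phenylsulfonyl)acetate
Product: 3 methyl 2-[(1R,4S)-4-hydroxycyclopent-2-en-1-yl]-2-(phenylsulfonyl)acetate (cis ring)
Conditions: 2, NaH, THF, 0 °C; then 1, Pd(PPh3)4 (3 mol%), THF, 25–50 °C
Reagents that add atoms: none
Why: Tsuji–Trost allylic alkylation in which zerovalent palladium ionises the acetate (not the hydroxyl) with inversion and the soft sulfonylacetate anion attacks anti to the metal at the allyl terminus remote from the carbinol, so the new C–C bond (future C18') should form with net retention, cis to OH.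

Step 2
Reactants: 3 methyl 2-[(1R,4S)-4-hydroxycyclopent-2-en-1-yl]-2-(phenylsulfonyl)acetate
Product: 4 methyl 2-[(1S,4S)-4-hydroxycyclopent-2-en-1-yl]acetate (cis ring)
Conditions: Mg turnings, MeOH, 25–50 °C
Reagents that add atoms: none
Why: Reductive desulfonylation of an α-sulfonyl ester by electron transfer from magnesium cleaves only the activated C–S bond and should leave the isolated alkene, the allylic alcohol and both ring centres untouched.

Step 3
Reactants: 4 methyl 2-[(1S,4S)-4-hydroxycyclopent-2-en-1-yl]acetate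
Product: 5 2-[(1S,4S)-4-hydroxycyclopent-2-en-1-yl]acetic acid
Conditions: LiOH, THF/H2O, 0–25 °C; then 1 M HCl to pH 3
Reagents that add atoms: lithium hydroxide, [Li+].[OH-] (supplies the carboxyl OH oxygen)
Why: Plain ester saponification; neither ring stereocentre is enolisable.

Step 4
Reactants: 5 2-[(1S,4S)-4-hydroxycyclopent-2-en-1-yl]acetic acid
Product: 7 (1R,5S)-2-oxabicyclo[3.3.0]oct-7-en-3-one (cis-fused vinyl lactone), via bridged δ-lactone 6 (not isolated)
Conditions: TsOH·H2O (cat.), toluene, 80 °C, Dean–Stark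
Reagents that add atoms: none
Why: Acid-catalysed lactonisation with allylic transposition, in which the allylic C–O bond of the hydroxy acid or of the first-formed bridged lactone ionises and the tethered carboxyl recaptures the allyl cation at the terminus next to the arm, so the less strained cis-fused γ-lactone should result under thermodynamic control with the C18' centre untouched and the new C–O bond necessarily cis to the arm.

Step 5
Reactants: 7 (1R,5S)-2-oxabicyclo[3.3.0]oct-7-en-3-one
Product: 8 (1S,4S,5S)-4-methyl-2-oxabicyclo[3.3.0]oct-7-en-3-one (methyl exo; the label at C1 changes by a priority switch only)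
Conditions: LDA (1.05 equiv), THF, −78 °C; then MeI, −78 to −40 °C
Reagents that add atoms: iodomethane, CI
Why: Lactone enolate alkylation in which the lithium enolate of the cis-fused bicyclic butyrolactone should be methylated on its convex face, anti to the cyclopentene ring, which sets C19'.

Step 6
Reactants: 8 (1S,4S,5S)-4-methyl-2-oxabicyclo[3.3.0]oct-7-en-3-one; 2 methyl (phenylsulfonyl)acetate
Product: 9 (2S)-2-[(1R,4S)-4-[2-methoxy-2-oxo-1-(phenylsulfonyl)ethyl]cyclopent-2-en-1-yl]propanoic acid (cis ring)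
Conditions: 2 (1.5 equiv), NaH, THF, 0 °C; then 8, Pd(PPh3)4 (5 mol%), THF, 25–50 °C; 1 M HCl work-up
Reagents that add atoms: none
Why: Tsuji–Trost opening of a vinyl lactone in which zerovalent palladium ionises the allylic lactone C–O bond anti and the sulfonylacetate anion adds anti to the metal at the allyl terminus remote from the propanoate arm, so the new bond at C15' should form with net retention, cis to the C18' arm across the ring CH2.

Step 7
Reactants: 9 (2S)-2-[(1R,4S)-4-[2-methoxy-2-oxo-1-(phenylsulfonyl)ethyl]cyclopent-2-en-1-yl]propanoic acid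
Product: 11 (2S)-2-[(1R,4S)-4-(phenylsulfonylmethyl)cyclopent-2-en-1-yl]propanoic acid, via diacid 10 (not isolated)
Conditions: LiOH, MeOH/H2O, 25–50 °C; 1 M HCl; then DMSO, 120 °C
Reagents that add atoms: none
Why: Saponification followed by thermal decarboxylation of the α-sulfonyl carboxylic acid (the sulfonyl group stabilises the developing carbanion), while the unactivated propanoic acid and its α-centre C19' should be unaffected.

Step 8
Reactants: 11 (2S)-2-[(1R,4S)-4-(phenylsulfonylmethyl)cyclopent-2-en-1-yl]propanoic acid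
Product: 12 (2S)-2-[(1S,3R)-3-(phenylsulfonylmethyl)cyclopentyl]propanoic acid (cis ring)
Conditions: TsNHNH2, NaOAc, DME/H2O, 85 °C
Reagents that add atoms: none
Why: Diimide reduction transfers H2 to the strained disubstituted ring alkene in a concerted syn fashion with no metal-allyl or alkene-migration pathway, so the two allylic centres C15' and C18' cannot scramble and the sulfone and acid are inert.

Step 9
Reactants: 12 (2S)-2-[(1S,3R)-3-(phenylsulfonylmethyl)cyclopentyl]propanoic acid
Product: 13 (2S)-2-[(1S,3R)-3-(phenylsulfonylmethyl)cyclopentyl]propan-1-ol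
Conditions: BH3·THF, THF, 0–25 °C; MeOH then aqueous work-up
Reagents that add atoms: none
Why: Chemoselective borane reduction of the carboxylic acid through its acyloxyborane gives the primary alcohol (future C20') without touching the sulfone or epimerising C19'.

Step 10
Reactants: 13 (2S)-2-[(1S,3R)-3-(phenylsulfonylmethyl)cyclopentyl]propan-1-ol
Product: 14 (2S)-2-[(1S,3R)-3-(phenylsulfonylmethyl)cyclopentyl]propyl 4-methylbenzenesulfonate
Conditions: TsCl, Et3N, DMAP (cat.), CH2Cl2, 0–25 °C
Reagents that add atoms: p-toluenesulfonyl chloride, Cc1ccc(cc1)S(Cl)(=O)=O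
Why: O-Sulfonylation of the primary alcohol installs the leaving group at C20'.

Step 11
Reactants: 14 (2S)-2-[(1S,3R)-3-(phenylsulfonylmethyl)cyclopentyl]propyl 4-methylbenzenesulfonate; 15 1-bromo-3-methylbutane
Product: 17 {[(1R,3S)-3-[(2R)-6-methylheptan-2-yl]cyclopentyl]methylsulfonyl}benzene, via isopentylmagnesium bromide 16 (not isolated)
Conditions: 15, Mg, THF, 40 °C; then 14, Li2CuCl4 (5 mol%), THF, −78 to −10 °C
Reagents that add atoms: none
Why: Copper-catalysed sp3–sp3 cross-coupling of a primary tosylate with an alkyl Grignard reagent forms C20'–C21' at a carbon that is not stereogenic, and at low temperature the cuprate pathway should outrun deprotonation of the sulfone CH2.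

Step 12
Reactants: 18 (2E,6E)-farnesol
Product: 19 (2E,6E)-farnesyl acetate
Conditions: Ac2O, pyridine, DMAP (cat.), CH2Cl2, 0–25 °C
Reagents that add atoms: acetic anhydride, CC(=O)OC(C)=O
Why: Acetylation protects the allylic alcohol (future C13') and deactivates the adjacent alkene towards the oxidation that follows.

Step 13
Reactants: 19 (2E,6E)-farnesyl acetate
Product: 20 (2E,6E,10E)-12-hydroxy-3,7,11-trimethyldodeca-2,6,10-trien-1-yl acetate
Conditions: SeO2 (0.3 equiv), t-BuOOH, salicylic acid (cat.), CH2Cl2, 0–25 °C, stopped at partial conversion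
Reagents that add atoms: tert-butyl hydroperoxide, CC(C)(C)OO (net oxygen source; SeO2, O=[Se]=O, is the catalytic carrier)
Why: Riley-type allylic oxidation (ene reaction then [2,3]-sigmatropic shift) prefers the terminal, most electron-rich trisubstituted alkene and its (E)-methyl group, so the (E)-allylic alcohol (future C2') should form with the alkene geometry retained.

Step 14
Reactants: 20 (2E,6E,10E)-12-hydroxy-3,7,11-trimethyldodeca-2,6,10-trien-1-yl acetate
Product: 21 (2E,6E,10E)-12-(tert-butyldimethylsilyloxy)-3,7,11-trimethyldodeca-2,6,10-trien-1-yl acetate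
Conditions: TBSCl, imidazole, DMF, 25 °C
Reagents that add atoms: tert-butyldimethylsilyl chloride, CC(C)(C)[Si](C)(C)Cl
Why: Standard silylation differentiates the two chain termini.

Step 15
Reactants: 21 (2E,6E,10E)-12-(tert-butyldimethylsilyloxy)-3,7,11-trimethyldodeca-2,6,10-trien-1-yl acetate
Product: 22 (2E,6E,10E)-12-(tert-butyldimethylsilyloxy)-3,7,11-trimethyldodeca-2,6,10-trien-1-ol
Conditions: K2CO3 (cat.), MeOH, 0–25 °C
Reagents that add atoms: none
Why: Base-catalysed transesterification removes the acetate while the silyl ether is stable.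

Step 16
Reactants: 22 (2E,6E,10E)-12-(tert-butyldimethylsilyloxy)-3,7,11-trimethyldodeca-2,6,10-trien-1-ol
Product: 23 (2E,6E,10E)-12-(tert-butyldimethylsilyloxy)-3,7,11-trimethyldodeca-2,6,10-trienyl bromide
Conditions: CBr4, PPh3, CH2Cl2, −20 to 0 °C
Reagents that add atoms: carbon tetrabromide, BrC(Br)(Br)Br
Why: Appel bromination converts the primary allylic alcohol into the primary (E)-allylic bromide under near-neutral conditions that spare the silyl ether.

Step 17
Reactants: 17 {[(1R,3S)-3-[(2R)-6-methylheptan-2-yl]cyclopentyl]methylsulfonyl}benzene; 23 (2E,6E,10E)-12-(tert-butyldimethylsilyloxy)-3,7,11-trimethyldodeca-2,6,10-trienyl bromide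
Product: 24 tert-butyldimethylsilyl ether of (2E,6E,10E)-2,6,10-trimethyl-13-(phenylsulfonyl)-13-[(1R,3S)-3-[(2R)-6-methylheptan-2-yl]cyclopentyl]trideca-2,6,10-trien-1-ol
Conditions: 17, n-BuLi, THF, −78 °C; then 23, −78 to −30 °C
Reagents that add atoms: none
Why: Sulfone carbanion alkylation by clean SN2 attack at the primary allylic bromide forms C13'–C14' without moving or isomerising the alkenes.

Step 18
Reactants: 24 silyl ether from step 17
Product: 25 (2E,6E,10E)-2,6,10-trimethyl-13-(phenylsulfonyl)-13-[(1R,3S)-3-[(2R)-6-methylheptan-2-yl]cyclopentyl]trideca-2,6,10-trien-1-ol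
Conditions: Bu4NF, THF, 0–25 °C
Reagents that add atoms: none
Why: Fluoride-induced desilylation frees the C2' allylic alcohol.

Step 19
Reactants: 25 allylic alcohol from step 18
Product: 26 (2E,6E,10E)-1-bromo-2,6,10-trimethyl-13-(phenylsulfonyl)-13-[(1R,3S)-3-[(2R)-6-methylheptan-2-yl]cyclopentyl]trideca-2,6,10-triene
Conditions: CBr4, PPh3, CH2Cl2, −20 to 0 °C
Reagents that add atoms: carbon tetrabromide, BrC(Br)(Br)Br
Why: Appel bromination gives the primary (E)-allylic bromide at C2'; sulfone and alkenes are inert.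

Step 20
Reactants: 27 menadione (2-methyl-1,4-naphthoquinone)
Product: 29 1,4-dimethoxy-2-methylnaphthalene, via menadiol 28 (not isolated)
Conditions: Na2S2O4, THF/H2O, 25 °C; then KOH, Me2SO4, N2, 25–50 °C
Reagents that add atoms: dimethyl sulfate, COS(=O)(=O)OC
Why: Dithionite reduces the quinone to the hydroquinone, which is O-methylated in the same flask (Williamson ether synthesis) before it can re-oxidise.

Step 21
Reactants: 29 1,4-dimethoxy-2-methylnaphthalene
Product: 30 2-(chloromethyl)-1,4-dimethoxy-3-methylnaphthalene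
Conditions: (CH2O)n, conc. HCl, HCl gas, AcOH, 60 °C
Reagents that add atoms: formaldehyde (as paraformaldehyde), C=O; hydrogen chloride, Cl
Why: Blanc chloromethylation should attack the only free position of the electron-rich dimethoxy ring (C3), which introduces C1'.

Step 22
Reactants: 30 2-(chloromethyl)-1,4-dimethoxy-3-methylnaphthalene
Product: 31 1,4-dimethoxy-2-methyl-3-(phenylsulfonylmethyl)naphthalene
Conditions: PhSO2Na, DMF, 25–60 °C
Reagents that add atoms: sodium benzenesulfinate, [Na+].[O-]S(=O)c1ccccc1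
Why: SN2 displacement of the benzylic chloride by sulfinate (S-alkylation) gives the sulfone.

Step 23
Reactants: 31 1,4-dimethoxy-2-methyl-3-(phenylsulfonylmethyl)naphthalene; 26 allylic bromide from step 19
Product: 32 1,4-dimethoxy-2-methyl-3-[(3E,7E,11E)-3,7,11-trimethyl-1,14-bis(phenylsulfonyl)-14-[(1R,3S)-3-[(2R)-6-methylheptan-2-yl]cyclopentyl]tetradeca-3,7,11-trien-1-yl]naphthalene
Conditions: 31, n-BuLi, THF, −78 °C; then 26, −78 to −20 °C
Reagents that add atoms: none
Why: Sulfone carbanion alkylation forms C1'–C2' by SN2 at the allylic bromide, and the stabilised benzylic anion is too weakly basic to deprotonate the C14' alkyl sulfone already in the electrophile.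

Step 24
Reactants: 32 bis-sulfone triene from step 23
Product: 33 1,4-dimethoxy-2-methyl-3-[(3E,7E,11E)-3,7,11-trimethyl-14-[(1S,3S)-3-[(2R)-6-methylheptan-2-yl]cyclopentyl]tetradeca-3,7,11-trien-1-yl]naphthalene
Conditions: 6% Na(Hg), Na2HPO4, MeOH/THF, −20 to 0 °C
Reagents that add atoms: none
Why: Buffered sodium-amalgam reductive desulfonylation (electron transfer, C–S cleavage, protonation) removes both sulfonyl groups, and since both are homoallylic no allylic radical or anion forms, so alkene position and E geometry should be kept.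

Step 25
Reactants: 33 all-E triene from step 24
Product: 34 1,4-dimethoxy-2-methyl-3-[(3S,7S,11R)-3,7,11-trimethyl-14-[(1R,3S)-3-[(2R)-6-methylheptan-2-yl]cyclopentyl]tetradecyl]naphthalene
Conditions: H2 (50 bar), [Ir(cod)(L*)][B(3,5-(CF3)2C6H3)4] (3 mol%), CH2Cl2, 25 °C
Reagents that add atoms: none
Why: In this iridium N,P-ligand catalysed asymmetric hydrogenation each alkene binds the cationic iridium dihydride, and migratory insertion followed by C–H reductive elimination delivers both hydrogens to one enantioface without chain walking, so six C–H bonds form across C3'=C4', C7'=C8' and C11'=C12' in one operation. The closest known reaction type is the hydrogenation of unfunctionalised all-E trisubstituted polyenes of the farnesol and tocotrienol type with iridium pyridine–phosphinite complexes bearing a non-coordinating tetraarylborate anion. No ring is closed in this step. C3', C7' and C11' are each set by the catalyst alone, which places the vinylic hydrogen of every alkene in the most hindered quadrant of its pocket. The step needs the same enantioface at all three alkenes, and this is secured by their uniform E geometry and identical pattern (arene side–C(Me)=CH–ring side), so one ligand antipode should give the 3'S,7'S,11'R array (one spatial sense; the R label at C11' is a priority switch). The aryl methyl ethers, the naphthalene and the remote ring stereocentres neither coordinate nor bias the reduction.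

Step 26
Reactants: 34 saturated hydroquinone dimethyl ether from step 25
Product: 35 2-methyl-3-[(3S,7S,11R)-3,7,11-trimethyl-14-[(1R,3S)-3-[(2R)-6-methylheptan-2-yl]cyclopentyl]tetradecyl]naphthalene-1,4-dione (target)
Conditions: (NH4)2Ce(NO3)6, MeCN/H2O, 0 °C
Reagents that add atoms: water, O
Why: Oxidative demethylation by tetravalent cerium proceeds through the arene radical cation, water addition and loss of methanol to give the quinone, while the saturated side chain is inert.

**Compound list**

1 | (1S,4R)-cis-4-acetoxycyclopent-2-en-1-ol | CC(=O)O[C@H]1C=C[C@@H](O)C1 | starting material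
2 | methyl (phenylsulfonyl)acetate | COC(=O)CS(=O)(=O)c1ccccc1 | starting material
3 | methyl 2-[(1R,4S)-4-hydroxycyclopent-2-en-1-yl]-2-(phenylsulfonyl)acetate | COC(=O)C([C@H]1C=C[C@@H](O)C1)S(=O)(=O)c1ccccc1 | intermediate
4 | methyl 2-[(1S,4S)-4-hydroxycyclopent-2-en-1-yl]acetate | COC(=O)C[C@H]1C=C[C@@H](O)C1 | intermediate
5 | 2-[(1S,4S)-4-hydroxycyclopent-2-en-1-yl]acetic acid | OC(=O)C[C@H]1C=C[C@@H](O)C1 | intermediate
6 | (1S,5S)-2-oxabicyclo[3.2.1]oct-6-en-3-one (bridged δ-lactone) | O=C2C[C@H]1C=C[C@@H](O2)C1 | intermediate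
7 | (1R,5S)-2-oxabicyclo[3.3.0]oct-7-en-3-one | O=C1C[C@@H]2CC=C[C@@H]2O1 | intermediate
8 | (1S,4S,5S)-4-methyl-2-oxabicyclo[3.3.0]oct-7-en-3-one | C[C@@H]1C(=O)O[C@H]2C=CC[C@@H]12 | intermediate
9 | (2S)-2-[(1R,4S)-4-[2-methoxy-2-oxo-1-(phenylsulfonyl)ethyl]cyclopent-2-en-1-yl]propanoic acid | C[C@H](C(=O)O)[C@@H]1C[C@H](C(C(=O)OC)S(=O)(=O)c2ccccc2)C=C1 | intermediate
10 | 2-[(1S,4R)-4-[(1S)-1-carboxyethyl]cyclopent-2-en-1-yl]-2-(phenylsulfonyl)acetic acid (diacid) | C[C@H](C(=O)O)[C@@H]1C[C@H](C(C(=O)O)S(=O)(=O)c2ccccc2)C=C1 | intermediate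
11 | (2S)-2-[(1R,4S)-4-(phenylsulfonylmethyl)cyclopent-2-en-1-yl]propanoic acid | C[C@H](C(=O)O)[C@@H]1C[C@H](CS(=O)(=O)c2ccccc2)C=C1 | intermediate
12 | (2S)-2-[(1S,3R)-3-(phenylsulfonylmethyl)cyclopentyl]propanoic acid | C[C@H](C(=O)O)[C@@H]1C[C@H](CS(=O)(=O)c2ccccc2)CC1 | intermediate
13 | (2S)-2-[(1S,3R)-3-(phenylsulfonylmethyl)cyclopentyl]propan-1-ol | C[C@H](CO)[C@@H]1C[C@H](CS(=O)(=O)c2ccccc2)CC1 | intermediate
14 | (2S)-2-[(1S,3R)-3-(phenylsulfonylmethyl)cyclopentyl]propyl 4-methylbenzenesulfonate | C[C@H](COS(=O)(=O)c1ccc(C)cc1)[C@@H]2C[C@H](CS(=O)(=O)c3ccccc3)CC2 | intermediate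
15 | 1-bromo-3-methylbutane | CC(C)CCBr | starting material
16 | isopentylmagnesium bromide | CC(C)CC[Mg]Br | intermediate
17 | {[(1R,3S)-3-[(2R)-6-methylheptan-2-yl]cyclopentyl]methylsulfonyl}benzene | O=S(=O)(C[C@@H]1CC[C@H]([C@H](C)CCCC(C)C)C1)c2ccccc2 | intermediate
18 | (2E,6E)-farnesol | CC(C)=CCC/C(C)=C/CC/C(C)=C/CO | starting material
19 | (2E,6E)-farnesyl acetate | CC(C)=CCC/C(C)=C/CC/C(C)=C/COC(C)=O | intermediate
20 | (2E,6E,10E)-12-hydroxy-3,7,11-trimethyldodeca-2,6,10-trien-1-yl acetate | OC/C(C)=C/CC/C(C)=C/CC/C(C)=C/COC(C)=O | intermediate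
21 | (2E,6E,10E)-12-(tert-butyldimethylsilyloxy)-3,7,11-trimethyldodeca-2,6,10-trien-1-yl acetate | CC(C)(C)[Si](C)(C)OC/C(C)=C/CC/C(C)=C/CC/C(C)=C/COC(C)=O | intermediate
22 | (2E,6E,10E)-12-(tert-butyldimethylsilyloxy)-3,7,11-trimethyldodeca-2,6,10-trien-1-ol | CC(C)(C)[Si](C)(C)OC/C(C)=C/CC/C(C)=C/CC/C(C)=C/CO | intermediate
23 | (2E,6E,10E)-12-(tert-butyldimethylsilyloxy)-3,7,11-trimethyldodeca-2,6,10-trienyl bromide | CC(C)(C)[Si](C)(C)OC/C(C)=C/CC/C(C)=C/CC/C(C)=C/CBr | intermediate
24 | tert-butyldimethylsilyl ether of (2E,6E,10E)-2,6,10-trimethyl-13-(phenylsulfonyl)-13-[(1R,3S)-3-[(2R)-6-methylheptan-2-yl]cyclopentyl]trideca-2,6,10-trien-1-ol | CC(C)(C)[Si](C)(C)OC/C(C)=C/CC/C(C)=C/CC/C(C)=C/CC([C@@H]1CC[C@H]([C@H](C)CCCC(C)C)C1)S(=O)(=O)c2ccccc2 | intermediate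
25 | (2E,6E,10E)-2,6,10-trimethyl-13-(phenylsulfonyl)-13-[(1R,3S)-3-[(2R)-6-methylheptan-2-yl]cyclopentyl]trideca-2,6,10-trien-1-ol | OC/C(C)=C/CC/C(C)=C/CC/C(C)=C/CC([C@@H]1CC[C@H]([C@H](C)CCCC(C)C)C1)S(=O)(=O)c2ccccc2 | intermediate
26 | (2E,6E,10E)-1-bromo-2,6,10-trimethyl-13-(phenylsulfonyl)-13-[(1R,3S)-3-[(2R)-6-methylheptan-2-yl]cyclopentyl]trideca-2,6,10-triene | BrC/C(C)=C/CC/C(C)=C/CC/C(C)=C/CC([C@@H]1CC[C@H]([C@H](C)CCCC(C)C)C1)S(=O)(=O)c2ccccc2 | intermediate
27 | menadione | CC1=CC(=O)c2ccccc2C1=O | starting material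
28 | menadiol (2-methylnaphthalene-1,4-diol) | Cc1cc(O)c2ccccc2c1O | intermediate
29 | 1,4-dimethoxy-2-methylnaphthalene | COc1cc(C)c(OC)c2ccccc12 | intermediate
30 | 2-(chloromethyl)-1,4-dimethoxy-3-methylnaphthalene | COc1c(C)c(CCl)c(OC)c2ccccc12 | intermediate
31 | 1,4-dimethoxy-2-methyl-3-(phenylsulfonylmethyl)naphthalene | COc1c(C)c(CS(=O)(=O)c3ccccc3)c(OC)c2ccccc12 | intermediate
32 | 1,4-dimethoxy-2-methyl-3-[(3E,7E,11E)-3,7,11-trimethyl-1,14-bis(phenylsulfonyl)-14-[(1R,3S)-3-[(2R)-6-methylheptan-2-yl]cyclopentyl]tetradeca-3,7,11-trien-1-yl]naphthalene | COc1c(C)c(C(C/C(C)=C/CC/C(C)=C/CC/C(C)=C/CC([C@@H]4CC[C@H]([C@H](C)CCCC(C)C)C4)S(=O)(=O)c5ccccc5)S(=O)(=O)c3ccccc3)c(OC)c2ccccc12 | intermediate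
33 | 1,4-dimethoxy-2-methyl-3-[(3E,7E,11E)-3,7,11-trimethyl-14-[(1S,3S)-3-[(2R)-6-methylheptan-2-yl]cyclopentyl]tetradeca-3,7,11-trien-1-yl]naphthalene | COc1c(C)c(CC/C(C)=C/CC/C(C)=C/CC/C(C)=C/CC[C@@H]3CC[C@H]([C@H](C)CCCC(C)C)C3)c(OC)c2ccccc12 | intermediate
34 | 1,4-dimethoxy-2-methyl-3-[(3S,7S,11R)-3,7,11-trimethyl-14-[(1R,3S)-3-[(2R)-6-methylheptan-2-yl]cyclopentyl]tetradecyl]naphthalene | COc1c(C)c(CC[C@@H](C)CCC[C@@H](C)CCC[C@@H](C)CCC[C@@H]3CC[C@H]([C@H](C)CCCC(C)C)C3)c(OC)c2ccccc12 | intermediate
35 | 2-methyl-3-[(3S,7S,11R)-3,7,11-trimethyl-14-[(1R,3S)-3-[(2R)-6-methylheptan-2-yl]cyclopentyl]tetradecyl]naphthalene-1,4-dione (CNP0182328.1) | CC1=C(CC[C@@H](C)CCC[C@@H](C)CCC[C@@H](C)CCC[C@@H]2CC[C@H]([C@H](C)CCCC(C)C)C2)C(=O)c2ccccc2C1=O | target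

**Step count and risks**

Total steps: 26. Longest linear sequence: 18 steps (steps 1–11, 17–19, 23–26).

Steps most likely to fail:

1. Step 25. Enantioface discrimination may be incomplete at one of the three alkenes (most likely C3'=C4', next to the bulky arene), or reduction may stall through catalyst deactivation; either would leave diastereomers that cannot be separated this late. Fallback (hydrogenate the linchpin first, then couple saturated iodides), setting out from 22 and returning at 34: the same iridium catalyst and H2 in CH2Cl2 would reduce 22, a farnesol-type allylic alcohol of the substrate class on which the catalyst is established, to (3R,7S,11S)-12-(tert-butyldimethylsilyloxy)-3,7,11-trimethyldodecan-1-ol F1, whose stereochemical purity can be checked before advanced material is committed. I2, PPh3 and imidazole would give (3R,7S,11S)-12-(tert-butyldimethylsilyloxy)-1-iodo-3,7,11-trimethyldodecane F2. Lithiated 17 would be alkylated with it (THF, DMPU) to the saturated silyloxy sulfone F3. Bu4NF would free the saturated sulfonyl alcohol F4, and I2, PPh3 and imidazole would give the saturated sulfonyl iodide F5. Lithiated 31 would be alkylated with F5 to the saturated bis-sulfone F6, and buffered sodium amalgam would remove both sulfonyl groups to give 34.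

2. Step 4. Under protic acid the allyl cation may lose a proton instead of being recaptured (diene formation and oligomers), or the transposition may stop at the bridged lactone. Fallback (palladium-mediated instead of cationic lactonisation), setting out from 5 and returning at 7: Ac2O and pyridine followed by aqueous work-up would give 2-[(1S,4S)-4-acetoxycyclopent-2-en-1-yl]acetic acid F7. Pd(PPh3)4 (cat.) and Et3N in THF would ionise the allylic acetate anti, and the tethered carboxylate would close anti to the metal onto the adjacent allyl terminus; this intramolecular allylic substitution by a carboxylate should give the cis-fused lactone 7 as the thermodynamic resting state under neutral conditions.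

3. Step 11. The Grignard reagent may deprotonate the sulfone CH2, and the resulting carbanion may displace the tosylate intramolecularly (a bridged bicyclic sulfone); coupling at the β-branched tosylate may also be slow. Fallback (olefination instead of alkylation, so no leaving group sits in the molecule), setting out from 13 and returning at 17: Dess–Martin periodinane would give (2S)-2-[(1S,3R)-3-(phenylsulfonylmethyl)cyclopentyl]propanal F8. Wittig reaction with the salt-free ylide from (3-methylbutyl)triphenylphosphonium bromide and NaN(SiMe3)2 at −78 °C (to limit epimerisation at C19') would give {[(1R,3S)-3-[(2S,3Z)-6-methylhept-3-en-2-yl]cyclopentyl]methylsulfonyl}benzene F9. Diimide reduction (TsNHNH2, NaOAc) would saturate the alkene without touching the allylic C19' centre and give 17.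

**Further compounds**

F1 | step 25 | (3R,7S,11S)-12-(tert-butyldimethylsilyloxy)-3,7,11-trimethyldodecan-1-ol | CC(C)(C)[Si](C)(C)OC[C@@H](C)CCC[C@@H](C)CCC[C@@H](C)CCO
F2 | step 25 | (3R,7S,11S)-12-(tert-butyldimethylsilyloxy)-1-iodo-3,7,11-trimethyldodecane | CC(C)(C)[Si](C)(C)OC[C@@H](C)CCC[C@@H](C)CCC[C@@H](C)CCI
F3 | step 25 | tert-butyldimethylsilyl ether of (2S,6S,10R)-2,6,10-trimethyl-13-(phenylsulfonyl)-13-[(1R,3S)-3-[(2R)-6-methylheptan-2-yl]cyclopentyl]tridecan-1-ol | CC(C)(C)[Si](C)(C)OC[C@@H](C)CCC[C@@H](C)CCC[C@@H](C)CCC([C@@H]1CC[C@H]([C@H](C)CCCC(C)C)C1)S(=O)(=O)c2ccccc2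
F4 | step 25 | (2S,6S,10R)-2,6,10-trimethyl-13-(phenylsulfonyl)-13-[(1R,3S)-3-[(2R)-6-methylheptan-2-yl]cyclopentyl]tridecan-1-ol | OC[C@@H](C)CCC[C@@H](C)CCC[C@@H](C)CCC([C@@H]1CC[C@H]([C@H](C)CCCC(C)C)C1)S(=O)(=O)c2ccccc2
F5 | step 25 | (2S,6S,10R)-1-iodo-2,6,10-trimethyl-13-(phenylsulfonyl)-13-[(1R,3S)-3-[(2R)-6-methylheptan-2-yl]cyclopentyl]tridecane | IC[C@@H](C)CCC[C@@H](C)CCC[C@@H](C)CCC([C@@H]1CC[C@H]([C@H](C)CCCC(C)C)C1)S(=O)(=O)c2ccccc2
F6 | step 25 | 1,4-dimethoxy-2-methyl-3-[(3S,7S,11R)-3,7,11-trimethyl-1,14-bis(phenylsulfonyl)-14-[(1R,3S)-3-[(2R)-6-methylheptan-2-yl]cyclopentyl]tetradecyl]naphthalene | COc1c(C)c(C(C[C@@H](C)CCC[C@@H](C)CCC[C@@H](C)CCC([C@@H]4CC[C@H]([C@H](C)CCCC(C)C)C4)S(=O)(=O)c5ccccc5)S(=O)(=O)c3ccccc3)c(OC)c2ccccc12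
F7 | step 4 | 2-[(1S,4S)-4-acetoxycyclopent-2-en-1-yl]acetic acid | OC(=O)C[C@H]1C=C[C@@H](OC(C)=O)C1
F8 | step 11 | (2S)-2-[(1S,3R)-3-(phenylsulfonylmethyl)cyclopentyl]propanal | C[C@H](C=O)[C@@H]1C[C@H](CS(=O)(=O)c2ccccc2)CC1
F9 | step 11 | {[(1R,3S)-3-[(2S,3Z)-6-methylhept-3-en-2-yl]cyclopentyl]methylsulfonyl}benzene | C[C@H](/C=C\CC(C)C)[C@@H]1C[C@H](CS(=O)(=O)c2ccccc2)CC1
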